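**Assumption:** the target has no stereocentre (it is achiral), so "single enantiomer" is taken to mean the one constitution drawn. The only stereo-element in the route is the Z double bond of 6, which disappears in step 4.

## Retrosynthetic overview

1. The pyrrole ring is made last. Its ring-closing bond is N1–C2, formed by condensation of a nitrogen already fixed on C5 (next to the acetyl group) with the C2 keto-ester carbonyl.
2. The C3–C4 bond forms in the same flask by conjugate addition of methyl indol-3-ylpyruvate (C2, C3, CO2Me) to a β-indolyl α-azido enone (N, C5, acetyl, C4).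
3. The azide is both the nitrogen source and the internal oxidant (loss of N2), so neither ammonia nor an external oxidant is needed.
4. The azido enone comes from indole-3-carbaldehyde and azidoacetone (Knoevenagel); azidoacetone comes from chloroacetone; the keto ester comes from indole-3-pyruvic acid.
5. Both indole rings are bought intact; the pyrrole is the only ring constructed.

## Route

**Step 1**
Reactants: 1 3-(1H-indol-3-yl)-2-oxopropanoic acid (indole-3-pyruvic acid)
Product: 2 methyl 3-(1H-indol-3-yl)-2-oxopropanoate
Conditions: MeI (1.2 equiv), KHCO3 (1.1 equiv), DMF, 0 °C to rt, Ar, dark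
Reagents that add atoms: iodomethane (CI)
Why: Carboxylate O-alkylation (SN2); KHCO3 deprotonates only the carboxylic acid, not the enol OH or the indole N–H, so only the ester forms, and no stereocentre is involved.

**Step 2**
Reactants: 3 1-chloropropan-2-one (chloroacetone)
Product: 4 1-azidopropan-2-one (azidoacetone)
Conditions: NaN3 (1.2 equiv), acetone/H2O 4:1, rt, 16 h; extracted into Et2O and used as a titrated solution, never concentrated to dryness
Reagents that add atoms: sodium azide, NaN3 ([Na+].[N-]=[N+]=[N-])
Why: SN2 displacement of an α-halo ketone by azide, accelerated by the adjacent carbonyl group.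

**Step 3**
Reactants: 5 1H-indole-3-carbaldehyde; 4 1-azidopropan-2-one (2 equiv)
Product: 6 (3Z)-3-azido-4-(1H-indol-3-yl)but-3-en-2-one
Conditions: pyrrolidine (20 mol %), AcOH (20 mol %), EtOH, 0 °C to rt, dark
Reagents that add atoms: none
Why: Knoevenagel condensation (loss of one water) through the pyrrolidine-derived iminium ion of the aldehyde, which overcomes its vinylogous-formamide character; the azidomethylene is the most acidic C–H of 4, and the Z alkene (indolyl trans to acetyl) is the thermodynamic product.

**Step 4**
Reactants: 2 methyl 3-(1H-indol-3-yl)-2-oxopropanoate (1.2 equiv); 6 (3Z)-3-azido-4-(1H-indol-3-yl)but-3-en-2-one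
Product: 9 methyl 5-acetyl-3,4-di(1H-indol-3-yl)-1H-pyrrole-2-carboxylate, via azido diketone 7 (not isolated), via imino diketone 8 (not isolated)
Conditions: Zn(OTf)2 (10 mol %), iPr2NEt (20 mol %), 4 Å MS, MeCN, 40 °C, Ar, dark; then AcOH (1 equiv), 40 °C
Reagents that add atoms: none
Why: Proposed new method: a Lewis-acid/soft-enolisation denitrogenative aza-annulation. Zn(OTf)2 binds the enol of 2 as a five-membered zinc chelate (C3 nucleophile) and activates the carbonyl of 6, whose indole nitrogen pushes to give a 3-alkylidene-indoleninium-type acceptor attacked only at C4. The resulting α-azido enolate (7 after protonation) expels N2 to give the N–H ketimine 8. Its nitrogen already sits on C5 beside the acetyl group, so the only carbonyl it can reach in a five-membered ring is the very electrophilic C2 keto-ester carbonyl. The ring-closing N1–C2 bond forms by condensation (loss of water, taken up by the sieves) and a proton shift aromatises the ring; the two transient sp3 centres at C3 and C4 become sp2, so no stereocentre remains. Closest known reaction type: the annulation of α-azido acrylates with 1,3-dicarbonyl compounds catalysed by divalent copper (Cu(NTf2)2), together with the base-induced N2 loss of α-azido ketones to α-imino ketones. New here are the α-keto ester enol as donor, the β-indolyl α-azido enone as acceptor, and redox-inert zinc, chosen so that the electron-rich enol is not oxidised to its homodimer.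

## Compound list

1 | 3-(1H-indol-3-yl)-2-oxopropanoic acid (indole-3-pyruvic acid) | O=C(O)C(=O)Cc1c[nH]c2ccccc12 | starting material
2 | methyl 3-(1H-indol-3-yl)-2-oxopropanoate (mainly as its enol) | COC(=O)C(=O)Cc1c[nH]c2ccccc12 | intermediate
3 | 1-chloropropan-2-one (chloroacetone) | CC(=O)CCl | starting material
4 | 1-azidopropan-2-one (azidoacetone) | CC(=O)CN=[N+]=[N-] | intermediate
5 | 1H-indole-3-carbaldehyde | O=Cc1c[nH]c2ccccc12 | starting material
6 | (3Z)-3-azido-4-(1H-indol-3-yl)but-3-en-2-one | CC(=O)/C(N=[N+]=[N-])=C/c1c[nH]c2ccccc12 | intermediate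
7 | methyl 5-azido-3,4-di(1H-indol-3-yl)-2,6-dioxoheptanoate (diastereomer mixture, not isolated) | COC(=O)C(=O)C(c1c[nH]c2ccccc12)C(c1c[nH]c2ccccc12)C(N=[N+]=[N-])C(C)=O | intermediate
8 | methyl 5-imino-3,4-di(1H-indol-3-yl)-2,6-dioxoheptanoate (diastereomer mixture, not isolated) | COC(=O)C(=O)C(c1c[nH]c2ccccc12)C(c1c[nH]c2ccccc12)C(=N)C(C)=O | intermediate
9 | methyl 5-acetyl-3,4-di(1H-indol-3-yl)-1H-pyrrole-2-carboxylate | COC(=O)c1[nH]c(C(C)=O)c(-c2c[nH]c3ccccc23)c1-c1c[nH]c2ccccc12 | target

## Step count and risks

Total steps: 4. Longest linear sequence: 3 (steps 2, 3, 4).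

**Step 4 (the new annulation).** Possible failures:
- the push-pull acceptor 6 is too unreactive;
- 6 rearranges thermally to a 2H-azirine above about 60 °C, which would give the 4-acetyl regioisomer;
- adduct 7 undergoes Michael/aldol cyclisation before N2 loss;
- 2 homodimerises.

Fallback with known chemistry, setting out from 2 and returning at 9. The enolate of 2 is dimerised oxidatively (DBU 1.05 equiv, then I2 0.5 equiv, THF, −78 °C to rt) to dimethyl 3,4-di(1H-indol-3-yl)-2,5-dioxohexanedioate F1, obtained as a mixture of the meso and racemic forms. The crude diketone is condensed with NH4OAc in AcOH at 60 °C (Paal–Knorr) to lycogarubin C F2. One ester is saponified with LiOH (1.05 equiv, THF/H2O, 0 °C) to 5-(methoxycarbonyl)-3,4-di(1H-indol-3-yl)-1H-pyrrole-2-carboxylic acid F3. Coupling with MeNHOMe·HCl (EDC·HCl, HOBt, iPr2NEt, DMF) gives methyl 5-[methoxy(methyl)carbamoyl]-3,4-di(1H-indol-3-yl)-1H-pyrrole-2-carboxylate F4. MeMgBr (4.5 equiv, THF, −20 to 0 °C) then deprotonates the three N–H groups and converts the Weinreb amide into the acetyl group of 9 through its stable magnesium chelate, while the ester is deactivated as part of the N-magnesiated pyrrole.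

**Step 3 (Knoevenagel on an unprotected indole aldehyde).** The aldehyde is a weak electrophile and 4 decomposes under amine bases.

Fallback, setting out from 5 and returning at 6. 5 is acylated with Boc2O/DMAP (MeCN, rt) to tert-butyl 3-formyl-1H-indole-1-carboxylate F5, in which the nitrogen lone pair no longer deactivates the aldehyde. Condensation with 4 (piperidine, AcOH cat., EtOH, −10 °C) gives tert-butyl 3-[(1Z)-2-azido-3-oxobut-1-en-1-yl]-1H-indole-1-carboxylate F6. K2CO3 in MeOH at 0 °C removes the activated carbamate and gives 6.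

**Step 1 (esterification of the oxidation-prone enol acid).** O- or C-methylation of the enol and decomposition of 1 are possible.

Fallback, setting out from 5 and returning at 2, which bypasses the free keto acid. Erlenmeyer condensation of 5 with N-acetylglycine (Ac2O, NaOAc, 100 °C) gives (4Z)-4-[(1-acetyl-1H-indol-3-yl)methylidene]-2-methyl-1,3-oxazol-5(4H)-one F7. NaOMe in MeOH at rt opens the azlactone and removes the indole N-acetyl group, giving methyl (2Z)-2-acetamido-3-(1H-indol-3-yl)prop-2-enoate F8. Hydrolysis of the enamide (HCl, MeOH/H2O, reflux) gives 2.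

## Further compounds

F1 | step 4 | dimethyl 3,4-di(1H-indol-3-yl)-2,5-dioxohexanedioate | COC(=O)C(=O)C(c1c[nH]c2ccccc12)C(c1c[nH]c2ccccc12)C(=O)C(=O)OC
F2 | step 4 | lycogarubin C (dimethyl 3,4-di(1H-indol-3-yl)-1H-pyrrole-2,5-dicarboxylate) | COC(=O)c1[nH]c(C(=O)OC)c(-c2c[nH]c3ccccc23)c1-c1c[nH]c2ccccc12
F3 | step 4 | 5-(methoxycarbonyl)-3,4-di(1H-indol-3-yl)-1H-pyrrole-2-carboxylic acid | COC(=O)c1[nH]c(C(=O)O)c(-c2c[nH]c3ccccc23)c1-c1c[nH]c2ccccc12
F4 | step 4 | methyl 5-[methoxy(methyl)carbamoyl]-3,4-di(1H-indol-3-yl)-1H-pyrrole-2-carboxylate | COC(=O)c1[nH]c(C(=O)N(C)OC)c(-c2c[nH]c3ccccc23)c1-c1c[nH]c2ccccc12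
F5 | step 3 | tert-butyl 3-formyl-1H-indole-1-carboxylate | CC(C)(C)OC(=O)n1cc(C=O)c2ccccc12
F6 | step 3 | tert-butyl 3-[(1Z)-2-azido-3-oxobut-1-en-1-yl]-1H-indole-1-carboxylate | CC(=O)/C(N=[N+]=[N-])=C/c1cn(C(=O)OC(C)(C)C)c2ccccc12
F7 | step 1 | (4Z)-4-[(1-acetyl-1H-indol-3-yl)methylidene]-2-methyl-1,3-oxazol-5(4H)-one | CC1=N/C(=C\c2cn(C(C)=O)c3ccccc23)C(=O)O1
F8 | step 1 | methyl (2Z)-2-acetamido-3-(1H-indol-3-yl)prop-2-enoate | COC(=O)/C(NC(C)=O)=C/c1c[nH]c2ccccc12
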